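**Retrosynthetic overview**
1. Lutein dimyristate ⇐ lutein (double O-acylation) ⇐ zeinoxanthin (enzymatic allylic hydroxylation at C3′ of the ε ring).
2. Zeinoxanthin ⇐ rubixanthin: the ε ring is closed on the finished C40 chain by a lycopene ε-cyclase, forming the C1′–C6′ bond.
3. Enabling feature: in the ε ring the gem-dimethyl carbon C1′ is bonded to C6′ and the ring double bond C4′=C5′ lies out of conjugation. Opening C1′–C6′ and moving one H from C2′ to C4′ reveals a ψ end with an isolated C1′=C2′ bond placed 1,5 to C5′=C6′, the pattern for a proton-triggered cation–olefin ring closure.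
4. Rubixanthin ⇐ C25 aldehyde + acyclic C15 phosphonium salt (from pseudoionone); C25 aldehyde ⇐ (3R)-C15 β-end phosphonium salt + C10 dialdehyde (two Wittig reactions).
5. Ring order: the β ring is bought closed, with C3 in place; the ε ring is the only ring closed in the route and is closed last (step 5).

Key step: step 5

Assumption: the (3R)-C15 phosphonium chloride 1 (industrial zeaxanthin intermediate) and (3E,5E)-pseudoionone 5 (separated from the commercial 5E/5Z mixture) are taken as purchasable.
Assumption: the ε-cyclase is taken to accept a ψ-end substrate whose far end is already a 3-hydroxy-β ring; ε-cyclases that cyclise both ends of lycopene do tolerate a far end that is already cyclic.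

**Route**

Step 1
Reactants: 1 (3R)-C15 β-end triphenylphosphonium chloride; 2 (2E,4E,6E)-2,7-dimethylocta-2,4,6-trienedial (C10 dialdehyde)
Product: 4 (3R)-3-hydroxy-12′-apo-β-caroten-12′-al, via C15 ylide 3 (not isolated)
Conditions: NaOMe, MeOH/CH2Cl2, 0 °C to rt, 2 in excess (2 equiv); then n-heptane, reflux (E-equilibration)
Reagents that add atoms: none
Why: Wittig olefination of the semi-stabilised allylic ylide with one formyl group of the dialdehyde used in excess; the new C11=C12 bond forms as an E/Z mixture that should equilibrate to E on heating, and C3 is not involved.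

Step 2
Reactants: 5 (3E,5E)-pseudoionone; 6 vinylmagnesium bromide
Product: 8 vinyl-ψ-ionol [(4E,6E)-3,7,11-trimethyldodeca-1,4,6,10-tetraen-3-ol, racemic], via bromomagnesium alkoxide 7 (not isolated)
Conditions: THF, −20 to 0 °C; sat. aq NH4Cl
Reagents that add atoms: vinylmagnesium bromide (6), C=C[Mg]Br
Why: Grignard 1,2-addition of the hard vinyl nucleophile to the dienone carbonyl; the new carbinol centre is of no consequence because it is lost in step 3.

Step 3
Reactants: 8 vinyl-ψ-ionol; 9 triphenylphosphine hydrobromide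
Product: 10 [(2E,4E,6E)-3,7,11-trimethyldodeca-2,4,6,10-tetraen-1-yl]triphenylphosphonium bromide
Conditions: MeOH/CH2Cl2, 0 °C to rt; crystallisation of the 2E salt from EtOAc
Reagents that add atoms: triphenylphosphine hydrobromide (9), [Br-].c1ccc(cc1)[PH+](c1ccccc1)c1ccccc1
Why: Acid-mediated allylic transposition (SN1/SN2′): the tertiary pentadienylic alcohol ionises and triphenylphosphine captures the delocalised cation at the primary terminus, which should give the conjugated salt with the isolated C10=C11 bond untouched.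

Step 4
Reactants: 4 (3R)-3-hydroxy-12′-apo-β-caroten-12′-al; 10 acyclic C15 phosphonium bromide
Product: 12 rubixanthin [(3R)-β,ψ-caroten-3-ol, all-E], via acyclic C15 ylide 11 (not isolated)
Conditions: NaOMe, MeOH/CH2Cl2, 0 °C to rt; then EtOH, reflux (E-equilibration), crystallisation, N2, dark
Reagents that add atoms: none
Why: Wittig olefination forming C11′=C12′; the hindered 11′Z isomer should equilibrate thermally to the all-E compound, and the free 3-hydroxy group tolerates the methoxide base.

Step 5
Reactants: 12 rubixanthin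
Product: 13 zeinoxanthin [(3R,6′R)-β,ε-caroten-3-ol]
Conditions: lycopene ε-cyclase (plant LCYE, recombinant membrane fraction), FAD, NADPH (cat., keeps the flavin reduced), 12 in phosphatidylcholine liposomes, HEPES pH 7.4, N2, dark, 30 °C
Reagents that add atoms: none
Why: The cyclase protonates the isolated C1′=C2′ bond at C2′ to give the tertiary C1′ cation, the C5′=C6′ bond of the folded ψ end adds to it through C6′, and the tertiary C5′ cation is quenched by loss of a C4′ proton, so the C1′–C6′ bond, the quaternary C1′ and the out-of-conjugation C4′=C5′ bond arise in one redox-neutral isomerisation. The closest known reaction is the native one of this enzyme class (flavin-dependent carotenoid cyclases), the conversion of the ψ end of lycopene into the ε end of δ-carotene. The ring closes in a 6-endo-trig cation–olefin mode through a chair-like fold imposed by the active site. C6′ is the only new stereocentre and should be set as R by the enzyme, which presents one face of the E-configured C5′=C6′ bond to C1′; the remote C3 carbinol is not touched. The step needs chemoselectivity for the ψ end over the conjugated undecaene, and regioselective loss of H-4′ rather than H-6′ (β ring) or H-18′ (γ ring). The first is secured by the substrate, whose only non-conjugated and basic trisubstituted alkene is C1′=C2′, lying 1,5 to the chain terminus; the second is secured by the positioned active-site base that distinguishes ε- from β-cyclases.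

Step 6
Reactants: 13 zeinoxanthin
Product: 14 lutein [(3R,3′R,6′R)-β,ε-carotene-3,3′-diol]
Conditions: carotenoid ε-ring hydroxylase (cytochrome P450 CYP97C1), ferredoxin, ferredoxin–NADP+ reductase, NADP+ (cat.), 2-propanol/NADP-dependent alcohol dehydrogenase, air (O2), liposomes, Tris pH 7.5, dark, 25 °C
Reagents that add atoms: dioxygen, O=O
Why: P450 allylic C–H hydroxylation (hydrogen abstraction and oxygen rebound, the native reaction of this hydroxylase class on zeinoxanthin) should oxidise only C3′, the allylic CH2 of the ε ring; the enzyme pocket fixes the new centre as 3′R (OH trans to the C6′ chain) with retention at the abstracted hydrogen.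

Step 7
Reactants: 14 lutein; 15 tetradecanoyl (myristoyl) chloride
Product: 16 lutein dimyristate [(3R,3′R,6′R)-β,ε-carotene-3,3′-diyl ditetradecanoate]
Conditions: 15 (2.5 equiv), pyridine, DMAP (cat.), CH2Cl2, 0 °C to rt, N2, dark
Reagents that add atoms: tetradecanoyl chloride (15), CCCCCCCCCCCCCC(=O)Cl
Why: DMAP-catalysed nucleophilic acyl substitution at both secondary alcohols under basic, non-ionising conditions, so the acid-labile allylic C3′–O bond is not broken and both carbinol centres keep their configuration.

**Compound list**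
1 | [(2E,4E)-5-[(4R)-4-hydroxy-2,6,6-trimethylcyclohex-1-en-1-yl]-3-methylpenta-2,4-dien-1-yl]triphenylphosphonium chloride | O[C@@H]1CC(C)=C(/C=C/C(C)=C/C[P+](c2ccccc2)(c2ccccc2)c2ccccc2)C(C)(C)C1.[Cl-] | starting material
2 | (2E,4E,6E)-2,7-dimethylocta-2,4,6-trienedial | O=C/C(C)=C/C=C/C=C(C)/C=O | starting material
3 | C15 β-end triphenylphosphorane (ylide of 1) | O[C@@H]1CC(C)=C(/C=C/C(C)=C/C=P(c2ccccc2)(c2ccccc2)c2ccccc2)C(C)(C)C1 | intermediate (not isolated)
4 | (3R)-3-hydroxy-12′-apo-β-caroten-12′-al | O[C@@H]1CC(C)=C(/C=C/C(C)=C/C=C/C(C)=C/C=C/C=C(C)/C=O)C(C)(C)C1 | intermediate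
5 | (3E,5E)-6,10-dimethylundeca-3,5,9-trien-2-one (pseudoionone) | CC(C)=CCC/C(C)=C/C=C/C(C)=O | starting material
6 | vinylmagnesium bromide | C=C[Mg]Br | starting material
7 | bromomagnesium (4E,6E)-3,7,11-trimethyldodeca-1,4,6,10-tetraen-3-olate | CC(C)=CCC/C(C)=C/C=C/C(C)(O[Mg]Br)C=C | intermediate (not isolated)
8 | (4E,6E)-3,7,11-trimethyldodeca-1,4,6,10-tetraen-3-ol (vinyl-ψ-ionol, racemic) | CC(C)=CCC/C(C)=C/C=C/C(C)(O)C=C | intermediate
9 | triphenylphosphine hydrobromide | [Br-].c1ccc(cc1)[PH+](c1ccccc1)c1ccccc1 | starting material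
10 | [(2E,4E,6E)-3,7,11-trimethyldodeca-2,4,6,10-tetraen-1-yl]triphenylphosphonium bromide | CC(C)=CCC/C(C)=C/C=C/C(C)=C/C[P+](c1ccccc1)(c1ccccc1)c1ccccc1.[Br-] | intermediate
11 | acyclic C15 triphenylphosphorane (ylide of 10) | CC(C)=CCC/C(C)=C/C=C/C(C)=C/C=P(c1ccccc1)(c1ccccc1)c1ccccc1 | intermediate (not isolated)
12 | rubixanthin, (3R)-β,ψ-caroten-3-ol | O[C@@H]1CC(C)=C(/C=C/C(C)=C/C=C/C(C)=C/C=C/C=C(C)/C=C/C=C(C)/C=C/C=C(C)/CCC=C(C)C)C(C)(C)C1 | intermediate
13 | zeinoxanthin, (3R,6′R)-β,ε-caroten-3-ol | O[C@@H]1CC(C)=C(/C=C/C(C)=C/C=C/C(C)=C/C=C/C=C(C)/C=C/C=C(C)/C=C/[C@H]2C(C)=CCCC2(C)C)C(C)(C)C1 | intermediate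
14 | lutein, (3R,3′R,6′R)-β,ε-carotene-3,3′-diol | O[C@@H]1CC(C)=C(/C=C/C(C)=C/C=C/C(C)=C/C=C/C=C(C)/C=C/C=C(C)/C=C/[C@H]2C(C)=C[C@H](O)CC2(C)C)C(C)(C)C1 | intermediate
15 | tetradecanoyl (myristoyl) chloride | CCCCCCCCCCCCCC(=O)Cl | starting material
16 | lutein dimyristate, (3R,3′R,6′R)-β,ε-carotene-3,3′-diyl ditetradecanoate | CCCCCCCCCCCCCC(=O)O[C@@H]1CC(C)=C(/C=C/C(C)=C/C=C/C(C)=C/C=C/C=C(C)/C=C/C=C(C)/C=C/[C@H]2C(C)=C[C@H](OC(=O)CCCCCCCCCCCCC)CC2(C)C)C(C)(C)C1 | target

**Count**
Total steps: 7. Longest linear sequence: 6 steps (5 → 8 → 10 → 12 → 13 → 14 → 16; steps 2 to 7).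

**Steps most likely to fail**

Step 5 (ε-cyclisation). The membrane enzyme may fail to bind or turn over a substrate whose far end is already cyclised and hydroxylated, or the lipophilic substrate may not be delivered from the liposome to the enzyme, so conversion stalls. The fallback sets out from 4 and comes back at 13. The ε end is taken with its ring and C6′ centre from (R)-α-ionone F1 (purchased). Addition of vinylmagnesium bromide (THF, 0 °C) should give (R)-vinyl-α-ionol F2. Triphenylphosphine hydrobromide in methanol should convert F2 into the ε-C15 phosphonium bromide F3 by allylic transposition. Wittig olefination of 4 with the ylide of F3 (NaOMe, MeOH/CH2Cl2), followed by thermal E-equilibration, should give zeinoxanthin 13, and the route continues with step 6.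

Step 6 (C3′ hydroxylation). Uncoupled turnover of the P450, slow electron transfer in the reconstituted system and oxidative bleaching of the polyene under air may leave most of the substrate unchanged or degraded. The fallback sets out from 4 and comes back at 14; the C3′ oxygen is put in chemically before the C40 stage. (R)-α-Ionone F1 is taken through Horner–Wadsworth–Emmons olefination with diethyl cyanomethylphosphonate (NaH, THF) to (R)-α-ionylideneacetonitrile F4. Allylic oxidation at ring C3 (tert-butyl hydroperoxide, catalytic metal or hypochlorite) should give the 3-oxo nitrile F5. Hydride reduction (NaBH4/CeCl3 or a bulky borohydride) and chromatographic separation of the C3 epimers should give the trans hydroxy nitrile F6, and DIBAL-H (CH2Cl2, −40 °C, hydrolytic work-up) the hydroxy aldehyde F7. On the β side, 4 is reduced with NaBH4 to the C25 diol F8 and converted with triphenylphosphine hydrobromide into the C25 phosphonium bromide F9. Wittig olefination of F7 with the ylide of F9 (NaOMe), then thermal E-equilibration, should give lutein 14, and the route continues with step 7.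

Step 4 (Wittig reaction to rubixanthin). Poor E/Z control at the new bond, incomplete thermal equilibration of 9′Z material carried in from the salt and decomposition of the acyclic ylide may give an isomer mixture that does not crystallise and is not accepted by the cyclase. The fallback sets out from 8 and comes back at 12. PBr3 (Et2O, −10 °C) should convert 8, with allylic transposition, into the C15 bromide F10. Michaelis–Arbuzov reaction with triethyl phosphite should give the diethyl phosphonate F11. Horner–Wadsworth–Emmons olefination of 4 with the anion of F11 (KOtBu, 2 equiv, THF/DMSO) is E-selective and should give rubixanthin 12.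

**Further compounds**
F1 | step 5 | (R)-α-ionone, (3E)-4-[(1R)-2,6,6-trimethylcyclohex-2-en-1-yl]but-3-en-2-one (purchased) | CC(=O)/C=C/[C@H]1C(C)=CCCC1(C)C
F2 | step 5 | (1E)-3-methyl-1-[(1R)-2,6,6-trimethylcyclohex-2-en-1-yl]penta-1,4-dien-3-ol (vinyl-α-ionol) | C=CC(C)(O)/C=C/[C@H]1C(C)=CCCC1(C)C
F3 | step 5 | [(2E,4E)-3-methyl-5-[(1R)-2,6,6-trimethylcyclohex-2-en-1-yl]penta-2,4-dien-1-yl]triphenylphosphonium bromide | c1ccccc1[P+](c1ccccc1)(c1ccccc1)C/C=C(C)/C=C/[C@H]1C(C)=CCCC1(C)C.[Br-]
F4 | step 6 | (2E,4E)-3-methyl-5-[(1R)-2,6,6-trimethylcyclohex-2-en-1-yl]penta-2,4-dienenitrile | N#C/C=C(C)/C=C/[C@H]1C(C)=CCCC1(C)C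
F5 | step 6 | (2E,4E)-3-methyl-5-[(1R)-2,6,6-trimethyl-4-oxocyclohex-2-en-1-yl]penta-2,4-dienenitrile | N#C/C=C(C)/C=C/[C@H]1C(C)=CC(=O)CC1(C)C
F6 | step 6 | (2E,4E)-5-[(1R,4R)-4-hydroxy-2,6,6-trimethylcyclohex-2-en-1-yl]-3-methylpenta-2,4-dienenitrile | N#C/C=C(C)/C=C/[C@H]1C(C)=C[C@H](O)CC1(C)C
F7 | step 6 | (2E,4E)-5-[(1R,4R)-4-hydroxy-2,6,6-trimethylcyclohex-2-en-1-yl]-3-methylpenta-2,4-dienal | O=C/C=C(C)/C=C/[C@H]1C(C)=C[C@H](O)CC1(C)C
F8 | step 6 | (3R)-12′-apo-β-carotene-3,12′-diol | O[C@@H]1CC(C)=C(/C=C/C(C)=C/C=C/C(C)=C/C=C/C=C(C)/CO)C(C)(C)C1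
F9 | step 6 | [(3R)-3-hydroxy-12′-apo-β-caroten-12′-yl]triphenylphosphonium bromide | O[C@@H]1CC(C)=C(/C=C/C(C)=C/C=C/C(C)=C/C=C/C=C(C)/C[P+](c2ccccc2)(c2ccccc2)c2ccccc2)C(C)(C)C1.[Br-]
F10 | step 4 | (2E,4E,6E)-1-bromo-3,7,11-trimethyldodeca-2,4,6,10-tetraene | CC(C)=CCC/C(C)=C/C=C/C(C)=C/CBr
F11 | step 4 | diethyl [(2E,4E,6E)-3,7,11-trimethyldodeca-2,4,6,10-tetraen-1-yl]phosphonate | CC(C)=CCC/C(C)=C/C=C/C(C)=C/CP(=O)(OCC)OCC
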